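**Retrosynthetic overview**

1. Leachianone A ⇐ removal of three MOM groups ⇐ C8–CH2 bond by Negishi coupling of an (S)-lavandulylzinc iodide (from an Evans deconjugative alkylation) with an 8-iodoflavanone, whose iodine replaces a C8–SiMe3 marker.
2. Ring C is the only ring that is built (rings A and B are bought as phloroglucinol and methyl 4-hydroxy-2-methoxybenzoate). It closes in one operation: a C4a≡C8a aryne of ring A takes up the chain O1–C2–C3–C4 of an (S)-β-silyloxy amide, O1 adding to C8a and the C4a carbanion to the C4 carbonyl.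
3. Enabling feature: the 1,3,5-oxygenation of ring A. The acetal oxygen on C5 (next to C4a) and the SiMe3 group on C8 (next to C8a) polarize the aryne in the same sense. The precursor, a 2,6-bis(trimethylsilyl)-3,5-bis(methoxymethoxy)phenyl triflate, is symmetric, so either silyl group may leave. The C2–O1 bond exists beforehand and is never broken, so C2 is carried through.
4. Stereocentres: C2 by Ru-catalysed asymmetric transfer hydrogenation of a β-keto amide; the side-chain centre by the Evans alkylation.
5. The lavandulyl group is joined after the aryne step on purpose: an aryne next to a prenyl-type chain would be lost to an intramolecular ene reaction.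

Key step: step 15

Remark: the side-chain stereocentre is S in lavandulol, its iodide and the zinc reagent and R once its CH2 carries ring A, only because the CIP priorities change; no bond at this centre is broken.

**Route**

Step 1
Reactants: 1 phloroglucinol (benzene-1,3,5-triol)
Product: 2 3,5-bis(methoxymethoxy)phenol
Conditions: MOMCl (2.0 equiv), K2CO3, acetone, 0 °C to rt; chromatography, mono-ether recycled
Reagents that add atoms: chloromethyl methyl ether (MOMCl), COCCl
Why: Williamson O-alkylation of the symmetric triol with two equivalents of the chloromethyl ether should give the bis-acetal as the main, separable member of a statistical set and leaves one free phenol, the oxygen that later becomes the triflate.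

Step 2
Reactants: 2 3,5-bis(methoxymethoxy)phenol
Product: 3 3,5-bis(methoxymethoxy)phenyl N,N-diethylcarbamate
Conditions: Et2NCOCl, K2CO3, MeCN, reflux
Reagents that add atoms: N,N-diethylcarbamoyl chloride, CCN(CC)C(=O)Cl
Why: O-carbamoylation of the phenol puts the strongest oxygen-based directing group for ortho-metalation on the one oxygen that will later be removed.

Step 3
Reactants: 3 3,5-bis(methoxymethoxy)phenyl N,N-diethylcarbamate
Product: 5 3,5-bis(methoxymethoxy)-2-(trimethylsilyl)phenyl N,N-diethylcarbamate, via ortho-lithiated carbamate 4 (not isolated)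
Conditions: s-BuLi, TMEDA, THF, −78 °C; then Me3SiCl, −78 °C to rt
Reagents that add atoms: chlorotrimethylsilane (Me3SiCl), C[Si](C)(C)Cl
Why: Snieckus directed ortho-metalation, in which carbamate and neighbouring acetal oxygen act together so that lithiation should occur between them and not between the two acetals, and silylation at −78 °C precedes any anionic ortho-Fries shift.

Step 4
Reactants: 5 3,5-bis(methoxymethoxy)-2-(trimethylsilyl)phenyl N,N-diethylcarbamate
Product: 7 3,5-bis(methoxymethoxy)-2,6-bis(trimethylsilyl)phenyl N,N-diethylcarbamate, via second ortho-lithiated carbamate 6 (not isolated)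
Conditions: s-BuLi, TMEDA, THF, −78 °C; then Me3SiCl, −78 °C to rt
Reagents that add atoms: chlorotrimethylsilane (Me3SiCl), C[Si](C)(C)Cl
Why: a second directed ortho-metalation at the remaining position between carbamate and acetal, followed by silylation, gives the symmetric bis-silane.

Step 5
Reactants: 7 3,5-bis(methoxymethoxy)-2,6-bis(trimethylsilyl)phenyl N,N-diethylcarbamate
Product: 8 3,5-bis(methoxymethoxy)-2,6-bis(trimethylsilyl)phenol
Conditions: LiAlH4, THF, reflux; then H2O
Reagents that add atoms: none
Why: hydride reduction of the aryl carbamate (acyl–oxygen cleavage) frees the phenol, the small hydride should reach the carbonyl between the two silyl groups, and aryl–silicon bonds and acetals are inert to LiAlH4.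

Step 6
Reactants: 8 3,5-bis(methoxymethoxy)-2,6-bis(trimethylsilyl)phenol
Product: 9 3,5-bis(methoxymethoxy)-2,6-bis(trimethylsilyl)phenyl trifluoromethanesulfonate
Conditions: Tf2O, pyridine, CH2Cl2, −20 °C to rt
Reagents that add atoms: trifluoromethanesulfonic anhydride (Tf2O), O=S(=O)(OS(=O)(=O)C(F)(F)F)C(F)(F)F
Why: O-triflation of the phenol gives a Kobayashi-type ortho-silylaryl triflate that is symmetric, with a silyl group on either side of the leaving group.

Step 7
Reactants: 10 methyl 4-hydroxy-2-methoxybenzoate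
Product: 11 methyl 2-methoxy-4-(methoxymethoxy)benzoate
Conditions: MOMCl, K2CO3, acetone, rt
Reagents that add atoms: chloromethyl methyl ether (MOMCl), COCCl
Why: Williamson O-alkylation protects the ring B phenol as the same acetal used on ring A, so that one acid treatment removes all three at the end.

Step 8
Reactants: 11 methyl 2-methoxy-4-(methoxymethoxy)benzoate; 12 N,N-dimethylacetamide
Product: 14 3-[2-methoxy-4-(methoxymethoxy)phenyl]-N,N-dimethyl-3-oxopropanamide, via lithium enolate of N,N-dimethylacetamide 13 (not isolated)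
Conditions: LiN(i-Pr)2 (2.2 equiv), 12 (2.2 equiv), THF, −78 °C; then 11, −78 to 0 °C; AcOH quench
Reagents that add atoms: none
Why: crossed Claisen condensation, in which the amide enolate acylates the non-enolizable aryl ester and the second equivalent of enolate deprotonates the β-keto amide as it forms, which drives the reaction and prevents a second addition.

Step 9
Reactants: 14 3-[2-methoxy-4-(methoxymethoxy)phenyl]-N,N-dimethyl-3-oxopropanamide
Product: 15 (3S)-3-hydroxy-3-[2-methoxy-4-(methoxymethoxy)phenyl]-N,N-dimethylpropanamide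
Conditions: RuCl[(S,S)-TsDPEN](p-cymene) (1 mol%), HCO2Na, H2O/MeOH, 40 °C
Reagents that add atoms: none
Why: Noyori–Ikariya asymmetric transfer hydrogenation of the aryl ketone, in which the (S,S)-catalyst should deliver hydride to the face that gives the S alcohol (the sense known for acetophenone), and this sets C2 of the target.

Step 10
Reactants: 15 (3S)-3-hydroxy-3-[2-methoxy-4-(methoxymethoxy)phenyl]-N,N-dimethylpropanamide
Product: 16 (3S)-3-[2-methoxy-4-(methoxymethoxy)phenyl]-N,N-dimethyl-3-[(trimethylsilyl)oxy]propanamide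
Conditions: 1-(trimethylsilyl)imidazole, CH2Cl2, rt
Reagents that add atoms: 1-(trimethylsilyl)imidazole, C[Si](C)(C)n1ccnc1
Why: neutral O-silylation turns the hydroxyl into a fluoride-labile trimethylsilyl ether, so that the alkoxide can be released in step 15 without any proton source.

Step 11
Reactants: 17 (4S)-4-benzyl-1,3-oxazolidin-2-one; 18 3-methylbut-2-enoyl chloride
Product: 20 (4S)-4-benzyl-3-(3-methylbut-2-enoyl)-1,3-oxazolidin-2-one, via lithium oxazolidinide 19 (not isolated)
Conditions: n-BuLi, THF, −78 °C; then 18, −78 to 0 °C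
Reagents that add atoms: none
Why: N-acylation of the lithiated Evans oxazolidinone with the acid chloride.

Step 12
Reactants: 20 (4S)-4-benzyl-3-(3-methylbut-2-enoyl)-1,3-oxazolidin-2-one; 21 1-bromo-3-methylbut-2-ene (prenyl bromide)
Product: 23 (4S)-4-benzyl-3-[(2S)-5-methyl-2-(prop-1-en-2-yl)hex-4-enoyl]-1,3-oxazolidin-2-one, via sodium dienolate 22 (not isolated)
Conditions: NaN(SiMe3)2, THF, −78 °C; then 21, −78 to −40 °C
Reagents that add atoms: none
Why: Evans asymmetric alkylation in its deconjugative form, in which γ-deprotonation gives the chelated Z-dienolate that is alkylated at the α-carbon on the face opposite the benzyl group, so that the S centre is set and the double bond moves into the isopropenyl position.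

Step 13
Reactants: 23 (4S)-4-benzyl-3-[(2S)-5-methyl-2-(prop-1-en-2-yl)hex-4-enoyl]-1,3-oxazolidin-2-one
Product: 24 (2S)-5-methyl-2-(prop-1-en-2-yl)hex-4-en-1-ol ((S)-lavandulol)
Conditions: LiBH4, H2O (1 equiv), Et2O, 0 °C
Reagents that add atoms: none
Why: reductive cleavage of the N-acyl oxazolidinone with LiBH4 should give the primary alcohol without epimerizing the α-centre or touching the alkenes, and it releases the auxiliary.

Step 14
Reactants: 24 (2S)-5-methyl-2-(prop-1-en-2-yl)hex-4-en-1-ol
Product: 25 (3S)-3-(iodomethyl)-2,6-dimethylhepta-1,5-diene ((S)-lavandulyl iodide)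
Conditions: I2, PPh3, imidazole, CH2Cl2, 0 °C
Reagents that add atoms: iodine, II
Why: Appel-type iodination (PPh3/I2/imidazole) displaces the activated primary hydroxyl by iodide at CH2, one carbon away from the stereocentre.

Step 15
Reactants: 9 3,5-bis(methoxymethoxy)-2,6-bis(trimethylsilyl)phenyl trifluoromethanesulfonate; 16 (3S)-3-[2-methoxy-4-(methoxymethoxy)phenyl]-N,N-dimethyl-3-[(trimethylsilyl)oxy]propanamide
Product: 29 (2S)-2-[2-methoxy-4-(methoxymethoxy)phenyl]-5,7-bis(methoxymethoxy)-8-(trimethylsilyl)-2,3-dihydro-4H-chromen-4-one, via potassium alkoxide 26 (not isolated), via aryne 27 (not isolated), via hemiaminal alkoxide 28 (not isolated)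
Conditions: 9 (1.0 equiv), 16 (1.5 equiv), KF, 18-crown-6, THF, 0 °C to rt; then AcOH, 0 °C
Reagents that add atoms: none
Why: Proposed new method: fluoride cleaves the O–Si bond of 16 to give alkoxide 26 and, by Kobayashi 1,2-elimination, strips one silyl group and the triflate from 9 to give aryne 27; the alkoxide oxygen adds to C8a, the carbanion so formed at C4a adds to the amide carbonyl, and the stable hemiaminal alkoxide 28 collapses to ketone and dimethylamine only on the acidic quench. The closest known reaction types are the aryne annulation of salicylate esters to xanthones and the aryne insertion into C–O and N–C(=O) bonds of carboxylic acids and amides; a β-oxido amide with an sp3 stereocentre has not been used as the four-atom partner. Ring C closes by intermolecular O1–C8a bond formation followed by a 6-exo-trig addition of the C4a carbanion to the C4 carbonyl. No lasting stereocentre is formed: C2, set in step 9, comes in with its C2–O1 bond intact (retention), and the ketone stays masked as 28 while base is present, so that no retro-oxa-Michael opening of ring C can scramble it. The step needs regioselective addition of the alkoxide, and both flanking groups secure it: the inductively withdrawing acetal oxygen on C5 and the electropositive SiMe3 group on C8 distort the aryne so that C8a is the electrophilic carbon and the carbanion develops at C4a next to oxygen, and since 9 is symmetric either silyl group may leave. The aryne carries no alkene, so no intramolecular ene reaction competes, and because the alkoxide comes from a silyl ether and not from an alcohol the medium holds no proton that could quench the carbanion before it cyclizes.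

Step 16
Reactants: 29 (2S)-2-[2-methoxy-4-(methoxymethoxy)phenyl]-5,7-bis(methoxymethoxy)-8-(trimethylsilyl)-2,3-dihydro-4H-chromen-4-one
Product: 30 (2S)-8-iodo-2-[2-methoxy-4-(methoxymethoxy)phenyl]-5,7-bis(methoxymethoxy)-2,3-dihydro-4H-chromen-4-one
Conditions: ICl (1.05 equiv), NaHCO3, CH2Cl2, −78 to 0 °C
Reagents that add atoms: iodine monochloride, ClI
Why: ipso-iododesilylation, an electrophilic aromatic substitution at the silicon-bearing carbon, in which the β-silicon effect should make attack at C8 faster than C–H iodination at C6 or on ring B, while the cold, buffered medium spares the acetals.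

Step 17
Reactants: 25 (3S)-3-(iodomethyl)-2,6-dimethylhepta-1,5-diene; 30 (2S)-8-iodo-2-[2-methoxy-4-(methoxymethoxy)phenyl]-5,7-bis(methoxymethoxy)-2,3-dihydro-4H-chromen-4-one
Product: 32 (2S)-2-[2-methoxy-4-(methoxymethoxy)phenyl]-5,7-bis(methoxymethoxy)-8-[(2R)-5-methyl-2-(prop-1-en-2-yl)hex-4-en-1-yl]-2,3-dihydro-4H-chromen-4-one, via alkylzinc iodide 31 (not isolated)
Conditions: 25, Zn dust (activated with BrCH2CH2Br and Me3SiCl), LiCl, THF, 40 °C; then 30, Pd(OAc)2 (4 mol%), SPhos (8 mol%), THF, rt to 40 °C
Reagents that add atoms: none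
Why: Negishi coupling, in which LiCl-assisted zinc insertion gives the primary alkylzinc iodide, which is too weakly basic to enolize the ketone or open ring C, and zerovalent palladium carrying a bulky biarylphosphine should couple it at the hindered C8–I bond faster than β-hydride elimination, with the side-chain centre untouched.

Step 18
Reactants: 32 (2S)-2-[2-methoxy-4-(methoxymethoxy)phenyl]-5,7-bis(methoxymethoxy)-8-[(2R)-5-methyl-2-(prop-1-en-2-yl)hex-4-en-1-yl]-2,3-dihydro-4H-chromen-4-one
Product: 33 leachianone A, (2S)-5,7-dihydroxy-2-(4-hydroxy-2-methoxyphenyl)-8-[(2R)-5-methyl-2-(prop-1-en-2-yl)hex-4-en-1-yl]-2,3-dihydro-4H-chromen-4-one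
Conditions: HCl (1.25 M in MeOH), 0 °C to rt
Reagents that add atoms: none
Why: acid-catalysed transacetalization in methanol removes the three methoxymethyl groups at low temperature, under which the isopropenyl and prenyl alkenes and the C2 centre should survive.

**Compound list**

1 | phloroglucinol (benzene-1,3,5-triol) | Oc1cc(O)cc(O)c1 | starting material
2 | 3,5-bis(methoxymethoxy)phenol | COCOc1cc(O)cc(OCOC)c1 | intermediate
3 | 3,5-bis(methoxymethoxy)phenyl N,N-diethylcarbamate | CCN(CC)C(=O)Oc1cc(OCOC)cc(OCOC)c1 | intermediate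
4 | [2-(diethylcarbamoyloxy)-4,6-bis(methoxymethoxy)phenyl]lithium | CCN(CC)C(=O)Oc1cc(OCOC)cc(OCOC)c1[Li] | intermediate
5 | 3,5-bis(methoxymethoxy)-2-(trimethylsilyl)phenyl N,N-diethylcarbamate | CCN(CC)C(=O)Oc1cc(OCOC)cc(OCOC)c1[Si](C)(C)C | intermediate
6 | [2-(diethylcarbamoyloxy)-4,6-bis(methoxymethoxy)-3-(trimethylsilyl)phenyl]lithium | CCN(CC)C(=O)Oc1c([Li])c(OCOC)cc(OCOC)c1[Si](C)(C)C | intermediate
7 | 3,5-bis(methoxymethoxy)-2,6-bis(trimethylsilyl)phenyl N,N-diethylcarbamate | CCN(CC)C(=O)Oc1c([Si](C)(C)C)c(OCOC)cc(OCOC)c1[Si](C)(C)C | intermediate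
8 | 3,5-bis(methoxymethoxy)-2,6-bis(trimethylsilyl)phenol | COCOc1cc(OCOC)c([Si](C)(C)C)c(O)c1[Si](C)(C)C | intermediate
9 | 3,5-bis(methoxymethoxy)-2,6-bis(trimethylsilyl)phenyl trifluoromethanesulfonate | COCOc1cc(OCOC)c([Si](C)(C)C)c(OS(=O)(=O)C(F)(F)F)c1[Si](C)(C)C | intermediate
10 | methyl 4-hydroxy-2-methoxybenzoate | COC(=O)c1ccc(O)cc1OC | starting material
11 | methyl 2-methoxy-4-(methoxymethoxy)benzoate | COCOc1ccc(C(=O)OC)c(OC)c1 | intermediate
12 | N,N-dimethylacetamide | CC(=O)N(C)C | starting material
13 | lithium 1-(dimethylamino)ethen-1-olate | [Li]OC(=C)N(C)C | intermediate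
14 | 3-[2-methoxy-4-(methoxymethoxy)phenyl]-N,N-dimethyl-3-oxopropanamide | COCOc1ccc(C(=O)CC(=O)N(C)C)c(OC)c1 | intermediate
15 | (3S)-3-hydroxy-3-[2-methoxy-4-(methoxymethoxy)phenyl]-N,N-dimethylpropanamide | COCOc1ccc([C@@H](O)CC(=O)N(C)C)c(OC)c1 | intermediate
16 | (3S)-3-[2-methoxy-4-(methoxymethoxy)phenyl]-N,N-dimethyl-3-[(trimethylsilyl)oxy]propanamide | COCOc1ccc([C@@H](O[Si](C)(C)C)CC(=O)N(C)C)c(OC)c1 | intermediate
17 | (4S)-4-benzyl-1,3-oxazolidin-2-one | O=C1N[C@@H](Cc2ccccc2)CO1 | starting material
18 | 3-methylbut-2-enoyl chloride | CC(C)=CC(=O)Cl | starting material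
19 | N-lithio-(4S)-4-benzyl-1,3-oxazolidin-2-one | [Li]N1[C@@H](Cc2ccccc2)COC1=O | intermediate
20 | (4S)-4-benzyl-3-(3-methylbut-2-enoyl)-1,3-oxazolidin-2-one | CC(C)=CC(=O)N1[C@@H](Cc2ccccc2)COC1=O | intermediate
21 | 1-bromo-3-methylbut-2-ene (prenyl bromide) | CC(C)=CCBr | starting material
22 | sodium (Z)-dienolate of 20 | C=C(C)/C=C(\O[Na])N1[C@@H](Cc2ccccc2)COC1=O | intermediate
23 | (4S)-4-benzyl-3-[(2S)-5-methyl-2-(prop-1-en-2-yl)hex-4-enoyl]-1,3-oxazolidin-2-one | C=C(C)[C@H](CC=C(C)C)C(=O)N1[C@@H](Cc2ccccc2)COC1=O | intermediate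
24 | (2S)-5-methyl-2-(prop-1-en-2-yl)hex-4-en-1-ol ((S)-lavandulol) | C=C(C)[C@H](CC=C(C)C)CO | intermediate
25 | (3S)-3-(iodomethyl)-2,6-dimethylhepta-1,5-diene | C=C(C)[C@H](CC=C(C)C)CI | intermediate
26 | potassium (1S)-3-(dimethylamino)-1-[2-methoxy-4-(methoxymethoxy)phenyl]-3-oxopropan-1-olate | COCOc1ccc([C@@H](O[K])CC(=O)N(C)C)c(OC)c1 | intermediate
27 | 3,5-bis(methoxymethoxy)-6-(trimethylsilyl)benzyne (aryne across C4a and C8a) | COCOC1=CC(OCOC)=C([Si](C)(C)C)C#C1 | intermediate
28 | potassium (2S)-4-(dimethylamino)-2-[2-methoxy-4-(methoxymethoxy)phenyl]-5,7-bis(methoxymethoxy)-8-(trimethylsilyl)-3,4-dihydro-2H-chromen-4-olate (both C4 epimers) | COCOc1ccc([C@@H]2CC(O[K])(N(C)C)c3c(OCOC)cc(OCOC)c([Si](C)(C)C)c3O2)c(OC)c1 | intermediate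
29 | (2S)-2-[2-methoxy-4-(methoxymethoxy)phenyl]-5,7-bis(methoxymethoxy)-8-(trimethylsilyl)-2,3-dihydro-4H-chromen-4-one | COCOc1ccc([C@@H]2CC(=O)c3c(OCOC)cc(OCOC)c([Si](C)(C)C)c3O2)c(OC)c1 | intermediate
30 | (2S)-8-iodo-2-[2-methoxy-4-(methoxymethoxy)phenyl]-5,7-bis(methoxymethoxy)-2,3-dihydro-4H-chromen-4-one | COCOc1ccc([C@@H]2CC(=O)c3c(OCOC)cc(OCOC)c(I)c3O2)c(OC)c1 | intermediate
31 | [(2S)-5-methyl-2-(prop-1-en-2-yl)hex-4-en-1-yl]zinc iodide | C=C(C)[C@H](CC=C(C)C)C[Zn]I | intermediate
32 | (2S)-2-[2-methoxy-4-(methoxymethoxy)phenyl]-5,7-bis(methoxymethoxy)-8-[(2R)-5-methyl-2-(prop-1-en-2-yl)hex-4-en-1-yl]-2,3-dihydro-4H-chromen-4-one | C=C(C)[C@H](CC=C(C)C)Cc1c(OCOC)cc(OCOC)c2c1O[C@H](c1ccc(OCOC)cc1OC)CC2=O | intermediate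
33 | leachianone A | C=C(C)[C@H](CC=C(C)C)Cc1c(O)cc(O)c2c1O[C@H](c1ccc(O)cc1OC)CC2=O | target

**Summary**

Total step count: 18. Longest linear sequence: 10 steps (steps 1 to 6, then 15 to 18).

Steps most likely to fail:

Step 15 (proposed new method). What may go wrong: the C4a carbanion is protonated (by the amide α-CH2 or by traces of water) before it closes onto the amide, or the alkoxide is used up by attack at silicon or sulfur of 9, so that open-chain aryl ethers form instead of ring C. The fallback uses known chemistry and sets out from 9: the aryne insertion into the C–O bond of an α,β-unsaturated carboxylic acid with oxa-Michael closure, a known entry to chroman-4-ones. Commercial 4-hydroxy-2-methoxybenzaldehyde would be protected (MOMCl, K2CO3) as 2-methoxy-4-(methoxymethoxy)benzaldehyde F1 and condensed with malonic acid (pyridine, piperidine, Knoevenagel–Doebner) to (2E)-3-[2-methoxy-4-(methoxymethoxy)phenyl]prop-2-enoic acid F2. F2 and 9 with CsF in THF at about 100 °C should give, by carboxylate addition at C8a and acyl shift to C4a, the 2'-hydroxychalcone (2E)-1-[2-hydroxy-4,6-bis(methoxymethoxy)-3-(trimethylsilyl)phenyl]-3-[2-methoxy-4-(methoxymethoxy)phenyl]prop-2-en-1-one F3, which closes (in the same flask or with NaOAc in EtOH) to the racemic flavanone. Preparative HPLC on a chiral phase would give 29, where the route is rejoined. The (2R)-enantiomer, (2R)-2-[2-methoxy-4-(methoxymethoxy)phenyl]-5,7-bis(methoxymethoxy)-8-(trimethylsilyl)-2,3-dihydro-4H-chromen-4-one F4, would be re-equilibrated with base through F3 and recycled.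

Step 17. What may go wrong: slow oxidative addition and transmetalation at the doubly ortho-substituted C8–I bond, so that protodeiodination and β-hydride elimination win, or skeletal isomerization of the homoallylic zinc reagent during zinc insertion. The fallback sets out from 25 and 30 and joins them directly by nickel-catalysed reductive cross-electrophile coupling (NiI2, 4,4'-di-tert-butyl-2,2'-bipyridine, Zn powder, NaI, DMPU, 60 °C). This needs no preformed organometallic, tolerates the ketone, and comes back to the route at 32. It makes no compound outside the list (F0).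

Step 16. What may go wrong: C–H iodination at C6 or at C5' of ring B competes with ipso substitution, or the acetals are lost to adventitious acid. The fallback sets out from 7 and moves both the iodination and the side-chain coupling in front of the aryne step, where no second arene is present.
- ICl (1 equiv) would replace one of the two equivalent silyl groups to give 2-iodo-3,5-bis(methoxymethoxy)-6-(trimethylsilyl)phenyl N,N-diethylcarbamate F5.
- Negishi coupling of F5 with zinc reagent 31 (conditions of step 17) would give 3,5-bis(methoxymethoxy)-2-[(2R)-5-methyl-2-(prop-1-en-2-yl)hex-4-en-1-yl]-6-(trimethylsilyl)phenyl N,N-diethylcarbamate F6.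
- LiAlH4 (as in step 5) would give 3,5-bis(methoxymethoxy)-2-[(2R)-5-methyl-2-(prop-1-en-2-yl)hex-4-en-1-yl]-6-(trimethylsilyl)phenol F7, and Tf2O/pyridine (as in step 6) its trifluoromethanesulfonate, 3,5-bis(methoxymethoxy)-2-[(2R)-5-methyl-2-(prop-1-en-2-yl)hex-4-en-1-yl]-6-(trimethylsilyl)phenyl trifluoromethanesulfonate F8.
- F8 and 16 would then be joined as in step 15, through 3,5-bis(methoxymethoxy)-6-[(2R)-5-methyl-2-(prop-1-en-2-yl)hex-4-en-1-yl]benzyne F9 and the potassium 4-(dimethylamino)chroman-4-olate adduct F10. Here 16 would be used in larger excess and at −40 °C, so that alkoxide capture outruns the intramolecular ene reaction of the aryne with the side-chain alkenes.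
- The AcOH quench gives 32, where the route is rejoined; steps 15 to 17 of the main route are bypassed.

Further compounds
F1 | step 15 | 2-methoxy-4-(methoxymethoxy)benzaldehyde | COCOc1ccc(C=O)c(OC)c1
F2 | step 15 | (2E)-3-[2-methoxy-4-(methoxymethoxy)phenyl]prop-2-enoic acid | COCOc1ccc(/C=C/C(=O)O)c(OC)c1
F3 | step 15 | (2E)-1-[2-hydroxy-4,6-bis(methoxymethoxy)-3-(trimethylsilyl)phenyl]-3-[2-methoxy-4-(methoxymethoxy)phenyl]prop-2-en-1-one | COCOc1ccc(/C=C/C(=O)c2c(OCOC)cc(OCOC)c([Si](C)(C)C)c2O)c(OC)c1
F4 | step 15 | (2R)-2-[2-methoxy-4-(methoxymethoxy)phenyl]-5,7-bis(methoxymethoxy)-8-(trimethylsilyl)-2,3-dihydro-4H-chromen-4-one | COCOc1ccc([C@H]2CC(=O)c3c(OCOC)cc(OCOC)c([Si](C)(C)C)c3O2)c(OC)c1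
F0 | step 17 | none | none
F5 | step 16 | 2-iodo-3,5-bis(methoxymethoxy)-6-(trimethylsilyl)phenyl N,N-diethylcarbamate | CCN(CC)C(=O)Oc1c(I)c(OCOC)cc(OCOC)c1[Si](C)(C)C
F6 | step 16 | 3,5-bis(methoxymethoxy)-2-[(2R)-5-methyl-2-(prop-1-en-2-yl)hex-4-en-1-yl]-6-(trimethylsilyl)phenyl N,N-diethylcarbamate | C=C(C)[C@H](CC=C(C)C)Cc1c(OCOC)cc(OCOC)c([Si](C)(C)C)c1OC(=O)N(CC)CC
F7 | step 16 | 3,5-bis(methoxymethoxy)-2-[(2R)-5-methyl-2-(prop-1-en-2-yl)hex-4-en-1-yl]-6-(trimethylsilyl)phenol | C=C(C)[C@H](CC=C(C)C)Cc1c(OCOC)cc(OCOC)c([Si](C)(C)C)c1O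
F8 | step 16 | 3,5-bis(methoxymethoxy)-2-[(2R)-5-methyl-2-(prop-1-en-2-yl)hex-4-en-1-yl]-6-(trimethylsilyl)phenyl trifluoromethanesulfonate | C=C(C)[C@H](CC=C(C)C)Cc1c(OCOC)cc(OCOC)c([Si](C)(C)C)c1OS(=O)(=O)C(F)(F)F
F9 | step 16 | 3,5-bis(methoxymethoxy)-6-[(2R)-5-methyl-2-(prop-1-en-2-yl)hex-4-en-1-yl]benzyne | C=C(C)[C@H](CC=C(C)C)CC1=C(OCOC)C=C(OCOC)C#C1
F10 | step 16 | potassium (2S)-4-(dimethylamino)-2-[2-methoxy-4-(methoxymethoxy)phenyl]-5,7-bis(methoxymethoxy)-8-[(2R)-5-methyl-2-(prop-1-en-2-yl)hex-4-en-1-yl]-3,4-dihydro-2H-chromen-4-olate | C=C(C)[C@H](CC=C(C)C)Cc1c(OCOC)cc(OCOC)c2c1O[C@H](c1ccc(OCOC)cc1OC)CC2(O[K])N(C)C
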